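**Plan**

1. Feature: in the aryl ring C1′–C6′, C3′–OH, C4′–H and C5′–OMe stand side by side, followed by prenyl (C6′), benzofuran-2-yl (C1′) and prenyl (C2′). Two unlike meta oxygens around the only ring CH are what a ketene carbonyl carbon and an alkoxyalkyne leave behind, so this ring can be built last from open-chain parts.
2. Cuts: first the 6-O-silyl group, then four ring bonds at once (C6′–C1′, C3′–C4′, C5′–C6′, C2′–C3′). This gives methoxyacetylene and an (E)-enone with benzofuranyl at Cα, prenyl at Cβ and a diazo- and prenyl-bearing Cα′.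
3. The diazo enone is cut at C=N2 (diazo transfer), at the enone C=C (aldol addition/dehydration with 4-methylpent-3-enal), at the α′-CH2–prenyl bond (ketone dianion alkylation) and at benzofuran C2–CH2 (lithiation/allylation, then Wacker oxidation).
4. Forward order: the benzofuran bicycle is bought as benzofuran-6-ol, the C14 chain grows from its C2 (steps 1–8), the benzene ring is the only ring formed (step 10), and desilylation ends the route.
5. Stereochemistry: the target has no stereocentre. The only stereo-element on the way is the E geometry of the enone, set by E1cB elimination and consumed on aromatisation.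

Key step: step 10

Remark 1: the SMILES holds no stereocentre. Rotation about the C2–C1′ axis (flanked on the furan side only by O and C3–H) is taken as free at room temperature, so the compound is treated as achiral and no enantiocontrol is needed.
Remark 2: methoxyacetylene is taken as not reliably purchasable and is therefore made in step 9.
Abbreviations: BF = 6-[(tert-butyldimethylsilyl)oxy]-1-benzofuran-2-yl; prenyl = 3-methylbut-2-en-1-yl. Primed locants are those of the aryl ring of the target.

**Step 1**
Reactants: 1 benzofuran-6-ol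
Product: 2 tert-butyl(1-benzofuran-6-yloxy)dimethylsilane
Conditions: TBSCl (1.2 equiv), imidazole (2.5 equiv), DMF, rt
Reagents that add atoms: tert-butyldimethylsilyl chloride, CC(C)(C)[Si](C)(C)Cl
Why: Imidazole-promoted silylation of a phenol is routine, and the aryl silyl ether removes the only acidic proton before the organolithium and enolate steps while staying cleavable by fluoride at the end.

**Step 2**
Reactants: 2 tert-butyl(1-benzofuran-6-yloxy)dimethylsilane; 3 allyl bromide
Product: 5 2-allyl-6-[(tert-butyldimethylsilyl)oxy]-1-benzofuran, via 2-lithiobenzofuran 4 (not isolated)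
Conditions: n-BuLi (1.1 equiv), THF, −78 °C; CuI (10 mol %), 3 (1.3 equiv), −78 °C → rt
Reagents that add atoms: n-butyllithium, [Li]CCCC (lithium stays only in 4)
Why: Benzofuran is metalated by n-BuLi at C2, next to the ring oxygen, well before any benzenoid C–H, and the heteroaryllithium is allylated by copper-assisted SN2 displacement of the allylic bromide.

**Step 3**
Reactants: 5 2-allyl-6-[(tert-butyldimethylsilyl)oxy]-1-benzofuran
Product: 6 1-(BF)propan-2-one
Conditions: PdCl2 (10 mol %), CuCl, O2 (1 atm), DMF/H2O 7:1, rt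
Reagents that add atoms: water, O (source of the ketone oxygen; O2 only reoxidises the metals)
Why: The Tsuji–Wacker oxidation turns a terminal alkene into the methyl ketone with Markovnikov selectivity, is routine for allylarenes, and should leave the aryl silyl ether and the benzofuran untouched at room temperature.

**Step 4**
Reactants: 6 1-(BF)propan-2-one; 7 prenyl bromide
Product: 9 1-(BF)-6-methylhept-5-en-2-one, via potassium lithium dianion 8 (not isolated)
Conditions: KH (1.05 equiv), THF, 0 °C; n-BuLi (1.05 equiv), TMEDA, 0 °C; 7 (1.0 equiv), −78 → 0 °C; AcOH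
Reagents that add atoms: potassium hydride, [K+].[H-] (potassium stays only in 8); n-butyllithium, [Li]CCCC (lithium stays only in 8)
Why: Alkylation of a ketone α,α′-dianion: KH removes the acidic proton between benzofuran and carbonyl, n-BuLi/TMEDA then removes a methyl proton, and only the less stabilised terminal carbanion is alkylated (SN2) by one equivalent of prenyl bromide, the surviving stabilised enolate blocking a second alkylation.

**Step 5**
Reactants: 10 4-methylpent-3-en-1-ol
Product: 11 4-methylpent-3-enal
Conditions: Dess–Martin periodinane (1.1 equiv), CH2Cl2, 0 °C → rt; solution used at once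
Reagents that add atoms: none
Why: The Dess–Martin oxidation runs under neutral, non-enolising conditions, so the β,γ-unsaturated aldehyde should form without migration of the double bond into conjugation if it is used directly.

**Step 6**
Reactants: 9 1-(BF)-6-methylhept-5-en-2-one; 11 4-methylpent-3-enal
Product: 13 7-(BF)-8-hydroxy-2,11-dimethyldodeca-2,10-dien-6-one (mixture of racemic diastereomers), via lithium enolate 12 (not isolated)
Conditions: LiHMDS (1.05 equiv), THF, −78 °C; 11 (1.3 equiv), −78 °C; AcOH, −78 °C
Reagents that add atoms: lithium hexamethyldisilazide, [Li]N([Si](C)(C)C)[Si](C)(C)C (lithium stays only in 12)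
Why: Directed aldol addition of a preformed lithium enolate: LiHMDS deprotonates only the far more acidic CH2 between benzofuran and carbonyl, carbonyl addition at −78 °C should outrun proton transfer from the sensitive aldehyde, and the two new stereocentres need no control because step 7 erases them.

**Step 7**
Reactants: 13 7-(BF)-8-hydroxy-2,11-dimethyldodeca-2,10-dien-6-one
Product: 15 (7E)-7-(BF)-2,11-dimethyldodeca-2,7,10-trien-6-one, via mesylate 14 (not isolated)
Conditions: MsCl (1.3 equiv), Et3N (3 equiv), CH2Cl2, 0 °C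
Reagents that add atoms: methanesulfonyl chloride, CS(=O)(=O)Cl (its atoms stay only in 14)
Why: Mesylation followed by E1cB elimination through the benzofuran-stabilised enolate loses the aldol configuration and should favour the E alkene, because the flat benzofuran can twist aside next to the chain whereas the acyl group would suffer A(1,3) strain.

**Step 8**
Reactants: 15 (7E)-7-(BF)-2,11-dimethyldodeca-2,7,10-trien-6-one
Product: 18 (7E)-7-(BF)-5-diazo-2,11-dimethyldodeca-2,7,10-trien-6-one, via cross-conjugated lithium enolate 16 (not isolated), via trifluoroacetyl ketone 17 (not isolated)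
Conditions: LiHMDS (1.1 equiv), THF, −78 °C; CF3CO2CH2CF3 (1.2 equiv), −78 °C; 5% aq HCl; then MsN3 (1.5 equiv), Et3N (1.5 equiv), H2O (1 equiv), MeCN, rt
Reagents that add atoms: lithium hexamethyldisilazide, [Li]N([Si](C)(C)C)[Si](C)(C)C (lithium stays only in 16); 2,2,2-trifluoroethyl trifluoroacetate, FC(F)(F)COC(=O)C(F)(F)F (CF3CO stays only in 17); methanesulfonyl azide, CS(=O)(=O)N=[N+]=[N-] (gives N2 to 18)
Why: Detrifluoroacetylative diazo transfer (the deacylative Regitz variant made for enones): LiHMDS forms the kinetic α′-enolate, helped by the E geometry that holds the doubly allylic γ-CH2 away from the lithium-bound carbonyl, C-trifluoroacetylation activates that carbon, and mesyl azide/Et3N then delivers N2 with loss of the trifluoroacetyl group.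

**Step 9**
Reactants: 19 chloroacetaldehyde dimethyl acetal
Product: 21 methoxyacetylene, via sodium methoxyacetylide 20 (not isolated)
Conditions: NaNH2 (3.2 equiv), liq. NH3, −33 °C; NH3 evaporated; cold sat. aq NaCl, −20 °C; distilled into cold ClCH2CH2Cl
Reagents that add atoms: sodium amide, [Na+].[NH2-] (sodium stays only in 20)
Why: Twofold base-induced elimination (methanol, then HCl) from an α-chloroacetal with sodium amide in liquid ammonia is the standard preparation of alkoxyacetylenes, the product being held as its sodium acetylide until hydrolysis and then distilled off thanks to its low boiling point.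

**Step 10**
Reactants: 18 (7E)-7-(BF)-5-diazo-2,11-dimethyldodeca-2,7,10-trien-6-one; 21 methoxyacetylene
Product: 26 3-(BF)-5-methoxy-2,4-bis(3-methylbut-2-enyl)phenol, via vinylketene 22 (not isolated), via vinylcyclobutenone 23 (not isolated), via dienylketene 24 (not isolated), via cyclohexadienone 25 (not isolated)
Conditions: 21 (5 equiv), ClCH2CH2Cl (0.1 M), hν (254 nm, quartz pressure tube), 0–10 °C; then 80 °C in the same closed vessel
Reagents that add atoms: none
Why: Photoexcitation of 18 releases dinitrogen while the C1′ alkenyl carbon migrates from the carbonyl carbon to the diazo carbon (Wolff rearrangement, bond C6′–C1′), and vinylketene 22 is caught by the ynol ether in a polar [2+2] in which the nucleophilic CH of 21 attacks the ketene carbonyl carbon (C3′–C4′) and the methoxy-stabilised carbon closes onto the ketene α-carbon (C5′–C6′). Heating opens 23 by a reversible conrotatory 4π cleavage of its C(=O)–C(quaternary) bond, and of the two possible dienylketenes only 24, with the alkenyl arm cis to the ketene, can go on while the other returns to 23. The benzene ring, the only ring that remains, closes by a disrotatory thermal 6π electrocyclisation between the ketene carbon and the alkene CH (C2′–C3′), and enolisation of 25 to the phenol makes the cascade irreversible. The closest known reaction type is the Danheiser benzannulation in its α-diazo ketone version with alkoxyacetylenes. No stereocentre is left in 26, since the quaternary carbon of 23 and the sp3 carbon of 25 (both racemic) become aromatic carbons. The step needs regiocontrol, secured by the polarisation of 21, which places OH and OMe meta with the CH between; it needs chemoselectivity for 21 over the prenyl alkenes and over ketene dimerisation, secured by an excess of the far more nucleophilic alkyne; and it needs a clean alkenyl shift and ring closure, helped by direct irradiation, by the E geometry of 18 (the C2′ chain points away from the ketene, so no 1,5-H shift, and H rather than alkyl lies inside the closing ring) and by cold photolysis, which stops at 23 so that no phenol is present to trap the ketene.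

**Step 11**
Reactants: 26 3-(BF)-5-methoxy-2,4-bis(3-methylbut-2-enyl)phenol
Product: 27 2-[3-hydroxy-5-methoxy-2,6-bis(3-methylbut-2-enyl)phenyl]-1-benzofuran-6-ol (CNP0324103.0)
Conditions: TBAF (1.1 equiv), AcOH (1.1 equiv), THF, 0 °C
Reagents that add atoms: none
Why: Fluoride-induced cleavage of the aryl silyl ether is driven by the strong Si–F bond, the acetic acid buffer keeps both phenols protonated, and the methyl ether, the prenyl groups and the benzofuran are inert.

**Compound list**

1 | benzofuran-6-ol | Oc1ccc2ccoc2c1 | starting material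
2 | tert-butyl(1-benzofuran-6-yloxy)dimethylsilane | CC(C)(C)[Si](C)(C)Oc1ccc2ccoc2c1 | intermediate
3 | allyl bromide | C=CCBr | starting material
4 | {6-[(tert-butyldimethylsilyl)oxy]-1-benzofuran-2-yl}lithium | [Li]c1cc2ccc(O[Si](C)(C)C(C)(C)C)cc2o1 | intermediate
5 | 2-allyl-6-[(tert-butyldimethylsilyl)oxy]-1-benzofuran | C=CCc1cc2ccc(O[Si](C)(C)C(C)(C)C)cc2o1 | intermediate
6 | 1-(BF)propan-2-one | CC(=O)Cc1cc2ccc(O[Si](C)(C)C(C)(C)C)cc2o1 | intermediate
7 | prenyl bromide (1-bromo-3-methylbut-2-ene) | CC(C)=CCBr | starting material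
8 | α,α′-dianion of 6 (O-potassium enolate, C-lithiated methyl terminus) | [Li]CC(O[K])=Cc1cc2ccc(O[Si](C)(C)C(C)(C)C)cc2o1 | intermediate
9 | 1-(BF)-6-methylhept-5-en-2-one | CC(C)=CCCC(=O)Cc1cc2ccc(O[Si](C)(C)C(C)(C)C)cc2o1 | intermediate
10 | 4-methylpent-3-en-1-ol | CC(C)=CCCO | starting material
11 | 4-methylpent-3-enal | CC(C)=CCC=O | intermediate
12 | lithium enolate of 9 (C1=C2, conjugated with the benzofuran) | CC(C)=CCCC(O[Li])=Cc1cc2ccc(O[Si](C)(C)C(C)(C)C)cc2o1 | intermediate
13 | 7-(BF)-8-hydroxy-2,11-dimethyldodeca-2,10-dien-6-one (racemic diastereomer mixture) | CC(C)=CCC(O)C(c1cc2ccc(O[Si](C)(C)C(C)(C)C)cc2o1)C(=O)CCC=C(C)C | intermediate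
14 | 8-O-methanesulfonate of 13 | CC(C)=CCC(OS(C)(=O)=O)C(c1cc2ccc(O[Si](C)(C)C(C)(C)C)cc2o1)C(=O)CCC=C(C)C | intermediate
15 | (7E)-7-(BF)-2,11-dimethyldodeca-2,7,10-trien-6-one | CC(C)=CC\C=C(/c1cc2ccc(O[Si](C)(C)C(C)(C)C)cc2o1)C(=O)CCC=C(C)C | intermediate
16 | lithium α′-enolate of 15 (C5=C6) | CC(C)=CC\C=C(/c1cc2ccc(O[Si](C)(C)C(C)(C)C)cc2o1)C(O[Li])=CCC=C(C)C | intermediate
17 | (7E)-7-(BF)-2,11-dimethyl-5-(trifluoroacetyl)dodeca-2,7,10-trien-6-one (racemic) | CC(C)=CC\C=C(/c1cc2ccc(O[Si](C)(C)C(C)(C)C)cc2o1)C(=O)C(CC=C(C)C)C(=O)C(F)(F)F | intermediate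
18 | (7E)-7-(BF)-5-diazo-2,11-dimethyldodeca-2,7,10-trien-6-one | CC(C)=CC\C=C(/c1cc2ccc(O[Si](C)(C)C(C)(C)C)cc2o1)C(=O)C(=[N+]=[N-])CC=C(C)C | intermediate
19 | chloroacetaldehyde dimethyl acetal (2-chloro-1,1-dimethoxyethane) | COC(CCl)OC | starting material
20 | sodium methoxyacetylide | COC#C[Na] | intermediate
21 | methoxyacetylene | COC#C | intermediate
22 | (3Z)-3-(BF)-7-methyl-2-(3-methylbut-2-enyl)octa-1,3,6-trien-1-one (vinylketene) | O=C=C(CC=C(C)C)/C(c1cc2ccc(O[Si](C)(C)C(C)(C)C)cc2o1)=C/CC=C(C)C | intermediate
23 | (±)-4-[(1Z)-1-(BF)-5-methylhexa-1,4-dienyl]-3-methoxy-4-(3-methylbut-2-enyl)cyclobut-2-en-1-one | COC1=CC(=O)C1(CC=C(C)C)/C(c2cc3ccc(O[Si](C)(C)C(C)(C)C)cc3o2)=C/CC=C(C)C | intermediate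
24 | (3E,5Z)-5-(BF)-3-methoxy-9-methyl-4-(3-methylbut-2-enyl)deca-1,3,5,8-tetraen-1-one (dienylketene) | O=C=C/C(OC)=C(CC=C(C)C)\C(c1cc2ccc(O[Si](C)(C)C(C)(C)C)cc2o1)=C\CC=C(C)C | intermediate
25 | (±)-5-(BF)-3-methoxy-4,6-bis(3-methylbut-2-enyl)cyclohexa-2,4-dien-1-one | COC1=CC(=O)C(CC=C(C)C)C(c2cc3ccc(O[Si](C)(C)C(C)(C)C)cc3o2)=C1CC=C(C)C | intermediate
26 | 3-(BF)-5-methoxy-2,4-bis(3-methylbut-2-enyl)phenol | COc1cc(O)c(CC=C(C)C)c(-c2cc3ccc(O[Si](C)(C)C(C)(C)C)cc3o2)c1CC=C(C)C | intermediate
27 | 2-[3-hydroxy-5-methoxy-2,6-bis(3-methylbut-2-enyl)phenyl]-1-benzofuran-6-ol | COc1cc(O)c(CC=C(C)C)c(-c2cc3ccc(O)cc3o2)c1CC=C(C)C | target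

**Total step count:** 11.
**Longest linear sequence:** 9 (steps 1, 2, 3, 4, 6, 7, 8, 10, 11); steps 5 and 9 are one-step side branches.

**Steps most likely to fail**

**Step 10.**
- What may go wrong: after loss of N2, a 1,2-hydride shift from the allylic CH2 next to the carbene centre may outrun the alkenyl migration. This is most likely if the crowded diazo ketone prefers the s-E conformer, which cannot rearrange in concert.
- The strongly absorbing vinylbenzofuran unit may also screen the diazo chromophore or scramble the alkene geometry, and capture by the volatile alkyne may lose against ketene dimerisation.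
- Fallback (sets out from 2, comes back at 22): the same vinylketene is made in the dark by dehydrochlorination.

Lithiation of 2 as in step 2 and acylation with N-methoxy-N-methylacetamide should give 1-(BF)ethan-1-one F1. Its lithium enolate (LDA, THF, −78 °C) is alkylated with 7 to 1-(BF)-5-methylhex-4-en-1-one F2. A Horner–Wadsworth–Emmons reaction with allyl diethylphosphonoacetate (NaH, THF, reflux) gives allyl 3-(BF)-7-methylocta-2,6-dienoate F3, whose E/Z composition does not matter. γ-Deprotonation (LDA, THF/DMPU, −78 °C) and α-alkylation of the extended enolate with 7 (deconjugative alkylation) should give allyl (3Z)-3-(BF)-7-methyl-2-(3-methylbut-2-enyl)octa-3,6-dienoate F4. Pd(PPh3)4/morpholine then frees (3Z)-3-(BF)-7-methyl-2-(3-methylbut-2-enyl)octa-3,6-dienoic acid F5 without touching the aryl silyl ether, and 1-chloro-N,N,2-trimethylprop-1-en-1-amine (CH2Cl2, 0 °C) converts it into the acid chloride F6. Slow addition of Et3N to F6 and excess 21 at 0 °C generates 22, which is captured to 23 and heated on as in step 10.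

**Step 8.**
- What may go wrong: the amide base or Et3N may remove the doubly allylic γ-proton, so that the skipped diene slides into conjugation. C-acylation at the substituted α′-carbon may also be sluggish.
- Fallback (sets out from 9, comes back at 18, and also bypasses steps 5–7): the C7=C8 alkene is kept masked as a quaternary selenide while the base chemistry is done.

The potassium enolate of 9 (KHMDS, THF/DMPU) is alkylated with 5-bromo-2-methylpent-2-ene (cat. Bu4NI) to 7-(BF)-2,11-dimethyldodeca-2,10-dien-6-one F7. Renewed enolisation and PhSeCl at −78 °C give 7-(BF)-2,11-dimethyl-7-(phenylselanyl)dodeca-2,10-dien-6-one F8, in which the α′-CH2 is the only acidic position. LiHMDS/CF3CO2CH2CF3 (ester present during deprotonation, to outrun selenium transfer between enolates) gives the 5-trifluoroacetyl selenide F9, and MsN3/Et3N gives the 5-diazo selenide F10. H2O2/pyridine (CH2Cl2, 0 °C) oxidises selenium to the selenoxide F11, whose syn elimination can only take a C8 hydrogen and should give 18.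

**Step 4.**
- What may go wrong: the second deprotonation may stay incomplete, or the benzofuran ring may be metalated instead of the methyl group. The mono-enolate would then be alkylated at the carbon next to the benzofuran.
- Fallback (sets out from 6, comes back at 15): prenylation is postponed until the acidic methylene has become the alkene, so that only ordinary mono-enolates are used.

LiHMDS enolisation of 6 and addition of 11 (−78 °C) should give 3-(BF)-4-hydroxy-7-methyloct-6-en-2-one F12. MsCl/Et3N converts it through the mesylate F13 into (3E)-3-(BF)-7-methylocta-3,6-dien-2-one F14. Kinetic deprotonation of the methyl group (LDA, THF, −78 °C) and alkylation with 7 then give 15.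

**Further compounds**

F1 | step 10 | 1-(BF)ethan-1-one | CC(=O)c1cc2ccc(O[Si](C)(C)C(C)(C)C)cc2o1
F2 | step 10 | 1-(BF)-5-methylhex-4-en-1-one | CC(C)=CCCC(=O)c1cc2ccc(O[Si](C)(C)C(C)(C)C)cc2o1
F3 | step 10 | allyl 3-(BF)-7-methylocta-2,6-dienoate (E/Z mixture) | C=CCOC(=O)C=C(CCC=C(C)C)c1cc2ccc(O[Si](C)(C)C(C)(C)C)cc2o1
F4 | step 10 | allyl (3Z)-3-(BF)-7-methyl-2-(3-methylbut-2-enyl)octa-3,6-dienoate (racemic) | C=CCOC(=O)C(CC=C(C)C)/C(c1cc2ccc(O[Si](C)(C)C(C)(C)C)cc2o1)=C/CC=C(C)C
F5 | step 10 | (3Z)-3-(BF)-7-methyl-2-(3-methylbut-2-enyl)octa-3,6-dienoic acid (racemic) | OC(=O)C(CC=C(C)C)/C(c1cc2ccc(O[Si](C)(C)C(C)(C)C)cc2o1)=C/CC=C(C)C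
F6 | step 10 | (3Z)-3-(BF)-7-methyl-2-(3-methylbut-2-enyl)octa-3,6-dienoyl chloride (racemic) | ClC(=O)C(CC=C(C)C)/C(c1cc2ccc(O[Si](C)(C)C(C)(C)C)cc2o1)=C/CC=C(C)C
F7 | step 8 | 7-(BF)-2,11-dimethyldodeca-2,10-dien-6-one (racemic) | CC(C)=CCCC(c1cc2ccc(O[Si](C)(C)C(C)(C)C)cc2o1)C(=O)CCC=C(C)C
F8 | step 8 | 7-(BF)-2,11-dimethyl-7-(phenylselanyl)dodeca-2,10-dien-6-one (racemic) | CC(C)=CCCC([Se]c1ccccc1)(c2cc3ccc(O[Si](C)(C)C(C)(C)C)cc3o2)C(=O)CCC=C(C)C
F9 | step 8 | 7-(BF)-2,11-dimethyl-7-(phenylselanyl)-5-(trifluoroacetyl)dodeca-2,10-dien-6-one | CC(C)=CCCC([Se]c1ccccc1)(c2cc3ccc(O[Si](C)(C)C(C)(C)C)cc3o2)C(=O)C(CC=C(C)C)C(=O)C(F)(F)F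
F10 | step 8 | 7-(BF)-5-diazo-2,11-dimethyl-7-(phenylselanyl)dodeca-2,10-dien-6-one (racemic) | CC(C)=CCCC([Se]c1ccccc1)(c2cc3ccc(O[Si](C)(C)C(C)(C)C)cc3o2)C(=O)C(=[N+]=[N-])CC=C(C)C
F11 | step 8 | 7-(BF)-5-diazo-2,11-dimethyl-7-(phenylseleninyl)dodeca-2,10-dien-6-one | CC(C)=CCCC([Se](=O)c1ccccc1)(c2cc3ccc(O[Si](C)(C)C(C)(C)C)cc3o2)C(=O)C(=[N+]=[N-])CC=C(C)C
F12 | step 4 | 3-(BF)-4-hydroxy-7-methyloct-6-en-2-one (racemic diastereomer mixture) | CC(=O)C(c1cc2ccc(O[Si](C)(C)C(C)(C)C)cc2o1)C(O)CC=C(C)C
F13 | step 4 | 4-O-methanesulfonate of F12 | CC(=O)C(c1cc2ccc(O[Si](C)(C)C(C)(C)C)cc2o1)C(CC=C(C)C)OS(C)(=O)=O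
F14 | step 4 | (3E)-3-(BF)-7-methylocta-3,6-dien-2-one | CC(C)=CC\C=C(/c1cc2ccc(O[Si](C)(C)C(C)(C)C)cc2o1)C(C)=O
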